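## Retrosynthetic overview

1. Target 29 comes from macrocyclic alcohol 27 by C9 acetylation and removal of the two silyl ethers; the C8 (S)-2-methylbutanoate is installed before ring closure.
2. The ten-membered carbocycle is closed last, at C9–C10, by an intramolecular Nozaki–Hiyama–Kishi alkenylation of α-acyloxy aldehyde 26, which sets C9. Ring order: γ-lactone first, carbocycle second.
3. Trans-lactone 21 (C6–C7 bond, C6 and C7 stereocentres) comes from enal 14 and allylic bromide 18 by the proposed chromium-catalysed anti-selective 2-(methoxycarbonyl)allylation and lactonisation.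
4. West enal 14 comes from but-2-yne-1,4-diol: both trisubstituted alkenes are made by hydroxyl-directed Ru-catalysed trans-hydrostannation and iodination, and C3–C4 by Negishi coupling.
5. East bromide 18 comes from (S)-glyceraldehyde acetonide (source of C8) and methyl acrylate by a Morita–Baylis–Hillman reaction and SN2′ bromination.

Assumption: locants C1–C15 follow germacrane numbering of the target (ring oxygen on C6, lactone carbonyl C12, exocyclic methylene C13, hydroxymethyl C14 on C10 and C15 on C4).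

Shorthand: TBDPS = tert-butyldiphenylsilyl; "iododienyl" = (1E,5Z)-7-(TBDPS-oxy)-2-[(TBDPS-oxy)methyl]-6-iodohepta-1,5-dien-1-yl; L1 = proposed C2-symmetric ligand 3,6-diphenyl-1,8-bis(4-tert-butyl-4,5-dihydro-1,3-oxazol-2-yl)-9H-carbazole.

## Route

Step 1
Reactants: 1 but-2-yne-1,4-diol
Product: 2 4-[(4-methoxybenzyl)oxy]but-2-yn-1-ol
Conditions: 1 (3 equiv), NaH (1 equiv), PMBCl (1 equiv), Bu4NI (cat.), THF/DMF, 0 °C to rt
Reagents that add atoms: 4-methoxybenzyl chloride COc1ccc(CCl)cc1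
Why: Williamson etherification of a symmetrical diol used in excess gives mainly the mono-ether, which is easily separated from recovered diol.

Step 2
Reactants: 2 4-[(4-methoxybenzyl)oxy]but-2-yn-1-ol
Product: 4 (2Z)-2-iodo-4-[(4-methoxybenzyl)oxy]but-2-en-1-ol, via vinylstannane 3 (not isolated)
Conditions: [Cp*RuCl]4 (2.5 mol%), Bu3SnH (1.1 equiv), CH2Cl2, rt; then I2 (1.1 equiv), 0 °C
Reagents that add atoms: iodine II; tributyltin hydride CCCC[SnH](CCCC)CCCC (tin stays only in 3)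
Why: Ruthenium-catalysed trans-hydrostannation of a propargylic alcohol puts tin on the carbon next to the free hydroxyl and hydrogen trans to it, and iododestannylation goes with retention, so iodine (later C3) is cis to C6.

Step 3
Reactants: 4 (2Z)-2-iodo-4-[(4-methoxybenzyl)oxy]but-2-en-1-ol; 5 (4-bromobut-1-yn-1-yl)trimethylsilane
Product: 7 (2E)-2-{2-[(4-methoxybenzyl)oxy]ethylidene}-6-(trimethylsilyl)hex-5-yn-1-ol, via alkylzinc bromide 6 (not isolated)
Conditions: 5 (2.5 equiv), Zn dust, LiCl, THF, 50 °C; then 4, Pd(OAc)2 (2 mol%), SPhos (4 mol%), THF, rt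
Reagents that add atoms: zinc [Zn] (zinc stays only in 6)
Why: Negishi sp3–sp2 cross-coupling of an alkylzinc halide with an alkenyl iodide goes with retention of alkene geometry and tolerates the free hydroxyl when the zinc reagent is in excess, so C3 stays cis to C6.

Step 4
Reactants: 7 (2E)-2-{2-[(4-methoxybenzyl)oxy]ethylidene}-6-(trimethylsilyl)hex-5-yn-1-ol
Product: 9 (6E)-6-{2-[(4-methoxybenzyl)oxy]ethylidene}hept-2-yne-1,7-diol, via dilithium alkoxide acetylide 8 (not isolated)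
Conditions: MeLi·LiBr (3 equiv), THF, 0 °C to rt; then (CH2O)n, 0 °C to rt; H2O
Reagents that add atoms: paraformaldehyde (as formaldehyde) C=O; methyllithium [Li]C (lithium stays only in 8)
Why: Methyllithium cleaves the alkynyl–silicon bond to the lithium acetylide, which adds to formaldehyde (acetylide hydroxymethylation) to install C14 as a propargylic alcohol.

Step 5
Reactants: 9 (6E)-6-{2-[(4-methoxybenzyl)oxy]ethylidene}hept-2-yne-1,7-diol
Product: 11 (2Z)-2-iodo-6-{(E)-2-[(4-methoxybenzyl)oxy]ethylidene}hept-2-ene-1,7-diol, via vinylstannane 10 (not isolated)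
Conditions: [Cp*RuCl]4 (2.5 mol%), Bu3SnH (1.1 equiv), CH2Cl2, rt; then I2 (1.05 equiv), 0 °C
Reagents that add atoms: iodine II; tributyltin hydride CCCC[SnH](CCCC)CCCC (tin stays only in 10)
Why: A second hydroxyl-directed trans-hydrostannation delivers tin to C10 (next to the propargylic OH) and hydrogen to C1 on the opposite side, and tin–iodine exchange with retention leaves iodine (later C9) cis to C2.

Step 6
Reactants: 11 (2Z)-2-iodo-6-{(E)-2-[(4-methoxybenzyl)oxy]ethylidene}hept-2-ene-1,7-diol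
Product: 12 (2Z)-1,7-bis(TBDPS-oxy)-2-iodo-6-{(E)-2-[(4-methoxybenzyl)oxy]ethylidene}hept-2-ene
Conditions: TBDPSCl (2.4 equiv), imidazole, DMF, rt
Reagents that add atoms: tert-butyl(chloro)diphenylsilane CC(C)(C)[Si](Cl)(c1ccccc1)c1ccccc1
Why: Standard silylation of two primary alcohols gives acid-stable silyl ethers that last until the final step.

Step 7
Reactants: 12 (2Z)-1,7-bis(TBDPS-oxy)-2-iodo-6-{(E)-2-[(4-methoxybenzyl)oxy]ethylidene}hept-2-ene
Product: 13 (2E,6Z)-8-(TBDPS-oxy)-3-[(TBDPS-oxy)methyl]-7-iodoocta-2,6-dien-1-ol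
Conditions: DDQ (1.2 equiv), CH2Cl2/pH 7 buffer (10:1), 0 °C
Reagents that add atoms: none
Why: Oxidative cleavage of the electron-rich 4-methoxybenzyl ether by DDQ leaves the silyl ethers, the alkenyl iodide and both alkenes untouched.

Step 8
Reactants: 13 (2E,6Z)-8-(TBDPS-oxy)-3-[(TBDPS-oxy)methyl]-7-iodoocta-2,6-dien-1-ol
Product: 14 (2E,6Z)-8-(TBDPS-oxy)-3-[(TBDPS-oxy)methyl]-7-iodoocta-2,6-dienal
Conditions: MnO2 (20 equiv), CH2Cl2, rt
Reagents that add atoms: none
Why: Allylic oxidation with MnO2 gives the enal without isomerising the trisubstituted alkene, as in the nerol to neral oxidation.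

Step 9
Reactants: 15 (4S)-2,2-dimethyl-1,3-dioxolane-4-carbaldehyde; 16 methyl acrylate
Product: 17 methyl 2-{[(4S)-2,2-dimethyl-1,3-dioxolan-4-yl](hydroxy)methyl}prop-2-enoate (both carbinol epimers)
Conditions: DABCO (0.5 equiv), 1,4-dioxane/H2O (1:1), rt, 3 d
Reagents that add atoms: none
Why: The Morita–Baylis–Hillman reaction joins the acrylate α-carbon (C11) to the aldehyde carbon (C7); the new carbinol centre is formed as a mixture that does not matter because C7 becomes sp2 in step 10, and C8 is not touched.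

Step 10
Reactants: 17 methyl 2-{[(4S)-2,2-dimethyl-1,3-dioxolan-4-yl](hydroxy)methyl}prop-2-enoate
Product: 18 methyl (2Z)-2-(bromomethyl)-3-[(4R)-2,2-dimethyl-1,3-dioxolan-4-yl]prop-2-enoate
Conditions: NBS (1.3 equiv), Me2S (1.5 equiv), CH2Cl2, 0 °C to rt
Reagents that add atoms: N-bromosuccinimide O=C1CCC(=O)N1Br
Why: The bromodimethylsulfonium reagent activates the Baylis–Hillman alcohol and bromide attacks in an SN2′ sense to give the rearranged primary allylic bromide under near-neutral conditions that spare the acetonide and C8.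

Step 11
Reactants: 14 (2E,6Z)-8-(TBDPS-oxy)-3-[(TBDPS-oxy)methyl]-7-iodoocta-2,6-dienal; 18 methyl (2Z)-2-(bromomethyl)-3-[(4R)-2,2-dimethyl-1,3-dioxolan-4-yl]prop-2-enoate
Product: 21 (4S,5R)-4-[(4R)-2,2-dimethyl-1,3-dioxolan-4-yl]-5-(iododienyl)-3-methylideneoxolan-2-one, via silyl ether 19 (not isolated), via hydroxy ester 20 (not isolated)
Conditions: CrCl2 (10 mol%), L1 (12 mol%, one enantiomer), i-Pr2NEt (30 mol%), Mn powder (2 equiv), TMSCl (1.5 equiv), THF, 0 °C to rt; then PPTS, MeOH, 0 °C; then PPTS, toluene, 50 °C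
Reagents that add atoms: chlorotrimethylsilane C[Si](C)(C)Cl (silicon stays only in 19)
Why: Proposed new method: a chromium-catalysed, ligand-controlled anti-selective 2-(methoxycarbonyl)allylation of an enal by a γ-substituted stereogenic 2-(bromomethyl)enoate, in which divalent chromium (regenerated by Mn) converts 18 into an allylchromium species of trivalent chromium whose alkene isomers interconvert by 1,3-metal shift, the tridentate ligand L1 penalises the chair transition state with an axial γ-substituent so that bond formation goes through the chair with the dioxolanyl group equatorial (C6/C7 anti, hence the trans-lactone), L1 selects the Si face of the aldehyde (6R; the ligand is used as the enantiomer with which a model enal shows Si-face addition) and the allyl unit reacts anti to its C8–O bond with H8 eclipsing the ester-bearing alkene carbon (matched case, 7S), TMSCl frees the catalyst as silyl ether 19 and mild acid then closes the lactone; the closest known reaction type is the catalytic asymmetric Nozaki–Hiyama–Kishi 2-(alkoxycarbonyl)allylation of aldehydes with unsubstituted 2-(bromomethyl)acrylates, together with stoichiometric CrCl2 Barbier lactone syntheses.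

Step 12
Reactants: 21 (4S,5R)-4-[(4R)-2,2-dimethyl-1,3-dioxolan-4-yl]-5-(iododienyl)-3-methylideneoxolan-2-one
Product: 22 (4R,5R)-4-[(1R)-1,2-dihydroxyethyl]-5-(iododienyl)-3-methylideneoxolan-2-one
Conditions: AcOH/H2O/THF (3:1:1), 40 °C
Reagents that add atoms: none
Why: Acid hydrolysis of the terminal isopropylidene acetal frees the C8/C9 diol while the TBDPS ethers, the alkenyl iodide and the lactone are stable to aqueous acetic acid (the C7 descriptor changes by priority only).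

Step 13
Reactants: 22 (4R,5R)-4-[(1R)-1,2-dihydroxyethyl]-5-(iododienyl)-3-methylideneoxolan-2-one
Product: 23 (4R,5R)-4-{(1R)-1-hydroxy-2-[(triethylsilyl)oxy]ethyl}-5-(iododienyl)-3-methylideneoxolan-2-one
Conditions: TESCl (1.05 equiv), pyridine, CH2Cl2, −40 °C
Reagents that add atoms: chlorotriethylsilane CC[Si](Cl)(CC)CC
Why: Silylation at low temperature is selective for the primary C9 hydroxyl over the hindered secondary C8 hydroxyl.

Step 14
Reactants: 23 (4R,5R)-4-{(1R)-1-hydroxy-2-[(triethylsilyl)oxy]ethyl}-5-(iododienyl)-3-methylideneoxolan-2-one; 24 (2S)-2-methylbutanoic acid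
Product: 25 (1R)-1-[(2R,3S)-2-(iododienyl)-4-methylidene-5-oxooxolan-3-yl]-2-[(triethylsilyl)oxy]ethyl (2S)-2-methylbutanoate
Conditions: DCC (1.5 equiv), DMAP (0.2 equiv), CH2Cl2, 0 °C to rt
Reagents that add atoms: none
Why: Steglich esterification acylates the only free hydroxyl (C8) and, having no ketene pathway, keeps the (S) centre of the acid.

Step 15
Reactants: 25 (1R)-1-[(2R,3S)-2-(iododienyl)-4-methylidene-5-oxooxolan-3-yl]-2-[(triethylsilyl)oxy]ethyl (2S)-2-methylbutanoate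
Product: 26 (1R)-1-[(2R,3S)-2-(iododienyl)-4-methylidene-5-oxooxolan-3-yl]-2-oxoethyl (2S)-2-methylbutanoate
Conditions: (COCl)2, DMSO, CH2Cl2, −78 to −40 °C; then Et3N, −78 to 0 °C
Reagents that add atoms: none
Why: Swern conditions oxidise primary triethylsilyl ethers directly to aldehydes, so no free C9 alcohol is formed that could take up the C8 acyl group, and the low temperature protects C8 from epimerisation.

Step 16
Reactants: 26 (1R)-1-[(2R,3S)-2-(iododienyl)-4-methylidene-5-oxooxolan-3-yl]-2-oxoethyl (2S)-2-methylbutanoate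
Product: 27 (6R,7S,8R,9S)-14,15-bis(TBDPS-oxy)-9-hydroxy-8-[(2S)-2-methylbutanoyloxy]germacra-1(10)Z,4E,11(13)-trien-12,6-olide
Conditions: CrCl2 (8 equiv), NiCl2 (0.08 equiv), degassed DMSO, rt, 26 added over 10 h (final 0.002 M)
Reagents that add atoms: none
Why: Intramolecular Nozaki–Hiyama–Kishi alkenylation (NiCl2-catalysed formation of an alkenylchromium species of trivalent chromium with retention of alkene geometry) closes the ten-membered ring, helped by the cis C4=C5 alkene and the trans-lactone, and the non-chelating chromium adds anti to the C8–O bond (polar Felkin–Anh) to give the 8,9-anti arrangement, that is 9S.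

Step 17
Reactants: 27 (6R,7S,8R,9S)-14,15-bis(TBDPS-oxy)-9-hydroxy-8-[(2S)-2-methylbutanoyloxy]germacra-1(10)Z,4E,11(13)-trien-12,6-olide
Product: 28 (6R,7S,8R,9S)-9-acetoxy-14,15-bis(TBDPS-oxy)-8-[(2S)-2-methylbutanoyloxy]germacra-1(10)Z,4E,11(13)-trien-12,6-olide
Conditions: Ac2O, pyridine, DMAP (cat.), CH2Cl2, 0 °C
Reagents that add atoms: acetic anhydride CC(=O)OC(C)=O
Why: Acetylation of the single free (allylic, secondary) hydroxyl is fast and leaves all stereocentres untouched.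

Step 18
Reactants: 28 (6R,7S,8R,9S)-9-acetoxy-14,15-bis(TBDPS-oxy)-8-[(2S)-2-methylbutanoyloxy]germacra-1(10)Z,4E,11(13)-trien-12,6-olide
Product: 29 CNP0207247.12, (6R,7S,8R,9S)-9-acetoxy-14,15-dihydroxy-8-[(2S)-2-methylbutanoyloxy]germacra-1(10)Z,4E,11(13)-trien-12,6-olide
Conditions: HF·pyridine, pyridine, THF, 0 °C to rt
Reagents that add atoms: none
Why: Fluoride desilylation under buffered acidic conditions removes both primary allylic TBDPS ethers without acyl migration or addition to the α-methylene lactone.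

## Compound list

1 | but-2-yne-1,4-diol | OCC#CCO | starting material
2 | 4-[(4-methoxybenzyl)oxy]but-2-yn-1-ol | OCC#CCOCc1ccc(OC)cc1 | intermediate
3 | (2Z)-4-[(4-methoxybenzyl)oxy]-2-(tributylstannyl)but-2-en-1-ol | OC/C(=C/COCc1ccc(OC)cc1)[Sn](CCCC)(CCCC)CCCC | intermediate (not isolated)
4 | (2Z)-2-iodo-4-[(4-methoxybenzyl)oxy]but-2-en-1-ol | OC/C(I)=C/COCc1ccc(OC)cc1 | intermediate
5 | (4-bromobut-1-yn-1-yl)trimethylsilane | C[Si](C)(C)C#CCCBr | starting material
6 | bromo[4-(trimethylsilyl)but-3-yn-1-yl]zinc | C[Si](C)(C)C#CCC[Zn]Br | intermediate (not isolated)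
7 | (2E)-2-{2-[(4-methoxybenzyl)oxy]ethylidene}-6-(trimethylsilyl)hex-5-yn-1-ol | OC/C(CCC#C[Si](C)(C)C)=C/COCc1ccc(OC)cc1 | intermediate
8 | dilithium alkoxide acetylide of 7 after loss of the silyl group | [Li]OC/C(CCC#C[Li])=C/COCc1ccc(OC)cc1 | intermediate (not isolated)
9 | (6E)-6-{2-[(4-methoxybenzyl)oxy]ethylidene}hept-2-yne-1,7-diol | OC/C(CCC#CCO)=C/COCc1ccc(OC)cc1 | intermediate
10 | (2Z)-6-{(E)-2-[(4-methoxybenzyl)oxy]ethylidene}-2-(tributylstannyl)hept-2-ene-1,7-diol | OC/C(CC/C=C(\[Sn](CCCC)(CCCC)CCCC)CO)=C/COCc1ccc(OC)cc1 | intermediate (not isolated)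
11 | (2Z)-2-iodo-6-{(E)-2-[(4-methoxybenzyl)oxy]ethylidene}hept-2-ene-1,7-diol | OC/C(CC/C=C(\I)CO)=C/COCc1ccc(OC)cc1 | intermediate
12 | (2Z)-1,7-bis[(tert-butyldiphenylsilyl)oxy]-2-iodo-6-{(E)-2-[(4-methoxybenzyl)oxy]ethylidene}hept-2-ene | CC(C)(C)[Si](c1ccccc1)(c1ccccc1)OC/C(CC/C=C(\I)CO[Si](c1ccccc1)(c1ccccc1)C(C)(C)C)=C/COCc1ccc(OC)cc1 | intermediate
13 | (2E,6Z)-8-[(tert-butyldiphenylsilyl)oxy]-3-{[(tert-butyldiphenylsilyl)oxy]methyl}-7-iodoocta-2,6-dien-1-ol | CC(C)(C)[Si](c1ccccc1)(c1ccccc1)OC/C(CC/C=C(\I)CO[Si](c1ccccc1)(c1ccccc1)C(C)(C)C)=C/CO | intermediate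
14 | (2E,6Z)-8-[(tert-butyldiphenylsilyl)oxy]-3-{[(tert-butyldiphenylsilyl)oxy]methyl}-7-iodoocta-2,6-dienal | CC(C)(C)[Si](c1ccccc1)(c1ccccc1)OC/C(CC/C=C(\I)CO[Si](c1ccccc1)(c1ccccc1)C(C)(C)C)=C/C=O | intermediate
15 | (4S)-2,2-dimethyl-1,3-dioxolane-4-carbaldehyde ((S)-glyceraldehyde acetonide) | O=C[C@@H]1COC(C)(C)O1 | starting material
16 | methyl acrylate | C=CC(=O)OC | starting material
17 | methyl 2-{[(4S)-2,2-dimethyl-1,3-dioxolan-4-yl](hydroxy)methyl}prop-2-enoate (carbinol epimers) | C=C(C(=O)OC)C(O)[C@@H]1COC(C)(C)O1 | intermediate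
18 | methyl (2Z)-2-(bromomethyl)-3-[(4R)-2,2-dimethyl-1,3-dioxolan-4-yl]prop-2-enoate | COC(=O)/C(CBr)=C/[C@@H]1COC(C)(C)O1 | intermediate
19 | methyl (3R,4R,5E,9Z)-11-[(tert-butyldiphenylsilyl)oxy]-6-{[(tert-butyldiphenylsilyl)oxy]methyl}-3-[(4R)-2,2-dimethyl-1,3-dioxolan-4-yl]-10-iodo-2-methylidene-4-[(trimethylsilyl)oxy]undeca-5,9-dienoate | C=C(C(=O)OC)[C@@H]([C@H](O[Si](C)(C)C)/C=C(/CO[Si](c1ccccc1)(c1ccccc1)C(C)(C)C)CC/C=C(\I)CO[Si](c1ccccc1)(c1ccccc1)C(C)(C)C)[C@@H]1COC(C)(C)O1 | intermediate (not isolated)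
20 | methyl (3S,4R,5E,9Z)-11-[(tert-butyldiphenylsilyl)oxy]-6-{[(tert-butyldiphenylsilyl)oxy]methyl}-3-[(4R)-2,2-dimethyl-1,3-dioxolan-4-yl]-4-hydroxy-10-iodo-2-methylideneundeca-5,9-dienoate | C=C(C(=O)OC)[C@@H]([C@H](O)/C=C(/CO[Si](c1ccccc1)(c1ccccc1)C(C)(C)C)CC/C=C(\I)CO[Si](c1ccccc1)(c1ccccc1)C(C)(C)C)[C@@H]1COC(C)(C)O1 | intermediate (not isolated)
21 | (4S,5R)-4-[(4R)-2,2-dimethyl-1,3-dioxolan-4-yl]-5-(iododienyl)-3-methylideneoxolan-2-one | C=C1C(=O)O[C@H](/C=C(/CO[Si](c2ccccc2)(c2ccccc2)C(C)(C)C)CC/C=C(\I)CO[Si](c2ccccc2)(c2ccccc2)C(C)(C)C)[C@H]1[C@@H]1COC(C)(C)O1 | intermediate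
22 | (4R,5R)-4-[(1R)-1,2-dihydroxyethyl]-5-(iododienyl)-3-methylideneoxolan-2-one | C=C1C(=O)O[C@H](/C=C(/CO[Si](c2ccccc2)(c2ccccc2)C(C)(C)C)CC/C=C(\I)CO[Si](c2ccccc2)(c2ccccc2)C(C)(C)C)[C@H]1[C@@H](O)CO | intermediate
23 | (4R,5R)-4-{(1R)-1-hydroxy-2-[(triethylsilyl)oxy]ethyl}-5-(iododienyl)-3-methylideneoxolan-2-one | C=C1C(=O)O[C@H](/C=C(/CO[Si](c2ccccc2)(c2ccccc2)C(C)(C)C)CC/C=C(\I)CO[Si](c2ccccc2)(c2ccccc2)C(C)(C)C)[C@H]1[C@@H](O)CO[Si](CC)(CC)CC | intermediate
24 | (2S)-2-methylbutanoic acid | CC[C@H](C)C(=O)O | starting material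
25 | (1R)-1-[(2R,3S)-2-(iododienyl)-4-methylidene-5-oxooxolan-3-yl]-2-[(triethylsilyl)oxy]ethyl (2S)-2-methylbutanoate | C=C1C(=O)O[C@H](/C=C(/CO[Si](c2ccccc2)(c2ccccc2)C(C)(C)C)CC/C=C(\I)CO[Si](c2ccccc2)(c2ccccc2)C(C)(C)C)[C@H]1[C@@H](OC(=O)[C@@H](C)CC)CO[Si](CC)(CC)CC | intermediate
26 | (1R)-1-[(2R,3S)-2-(iododienyl)-4-methylidene-5-oxooxolan-3-yl]-2-oxoethyl (2S)-2-methylbutanoate | C=C1C(=O)O[C@H](/C=C(/CO[Si](c2ccccc2)(c2ccccc2)C(C)(C)C)CC/C=C(\I)CO[Si](c2ccccc2)(c2ccccc2)C(C)(C)C)[C@H]1[C@@H](OC(=O)[C@@H](C)CC)C=O | intermediate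
27 | (6R,7S,8R,9S)-14,15-bis[(tert-butyldiphenylsilyl)oxy]-9-hydroxy-8-[(2S)-2-methylbutanoyloxy]germacra-1(10)Z,4E,11(13)-trien-12,6-olide | C=C1C(=O)O[C@@H]2/C=C(/CO[Si](c3ccccc3)(c3ccccc3)C(C)(C)C)CC/C=C(/CO[Si](c3ccccc3)(c3ccccc3)C(C)(C)C)[C@H](O)[C@H](OC(=O)[C@@H](C)CC)[C@@H]12 | intermediate
28 | (6R,7S,8R,9S)-9-acetoxy-14,15-bis[(tert-butyldiphenylsilyl)oxy]-8-[(2S)-2-methylbutanoyloxy]germacra-1(10)Z,4E,11(13)-trien-12,6-olide | C=C1C(=O)O[C@@H]2/C=C(/CO[Si](c3ccccc3)(c3ccccc3)C(C)(C)C)CC/C=C(/CO[Si](c3ccccc3)(c3ccccc3)C(C)(C)C)[C@H](OC(C)=O)[C@H](OC(=O)[C@@H](C)CC)[C@@H]12 | intermediate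
29 | CNP0207247.12, (6R,7S,8R,9S)-9-acetoxy-14,15-dihydroxy-8-[(2S)-2-methylbutanoyloxy]germacra-1(10)Z,4E,11(13)-trien-12,6-olide | C=C1C(=O)O[C@@H]2/C=C(/CO)CC/C=C(/CO)[C@H](OC(C)=O)[C@H](OC(=O)[C@@H](C)CC)[C@@H]12 | target

## Step count and weak points

Total step count: 18 (steps 1–8 west fragment, steps 9–10 east fragment, steps 11–18 after fragment union).
Longest linear sequence: 16 steps (steps 1–8, then 11–18).

Three steps most likely to fail:

**Step 11 (proposed new reaction).** Possible failures are syn addition giving the cis-lactone, reductive 1,4-elimination of the allylic dioxolane oxygen from the allylchromium species, and pinacol coupling of the enal. The fallback uses known chemistry, sets out from 15 (with enal 14 unchanged) and comes back at 21. Corey–Fuchs olefination of 15 (CBr4, PPh3) gives (4R)-4-(2,2-dibromoethenyl)-2,2-dimethyl-1,3-dioxolane F1. Treatment with n-BuLi and then methyl chloroformate gives methyl 3-[(4R)-2,2-dimethyl-1,3-dioxolan-4-yl]prop-2-ynoate F2. Syn-hydrometallation of the ynoate with [(Ph3P)CuH]6 (or i-Bu2AlH/HMPA) and trapping of the α-metallated acrylate with ICH2Bpin gives methyl (2Z)-3-[(4R)-2,2-dimethyl-1,3-dioxolan-4-yl]-2-[(4,4,5,5-tetramethyl-1,3,2-dioxaborolan-2-yl)methyl]prop-2-enoate F3, in which the dioxolanyl group is cis to the ester. This bench-stable allylboronate adds to 14 on heating in toluene or with Sc(OTf)3 (10 mol%) through a closed chair transition state, stereospecifically anti and anti to the C8–O bond, to give the O6-pinacolboryl derivative of 20 F4. Aqueous work-up gives 20, and PPTS in toluene closes the lactone to 21.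

**Step 15.** The α-acyloxy aldehyde may epimerise at C8 with amine base, or the direct oxidation of the silyl ether may be incomplete. The fallback sets out from 25 and comes back at 26. The triethylsilyl ether is first removed with PPTS in MeOH at 0 °C to give (1R)-2-hydroxy-1-[(2R,3S)-2-(iododienyl)-4-methylidene-5-oxooxolan-3-yl]ethyl (2S)-2-methylbutanoate F5. This alcohol is oxidised at once with TEMPO (cat.) and PhI(OAc)2 in CH2Cl2, an amine-free oxoammonium oxidation, to give 26.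

**Step 16.** The ring strain of the ten-membered ring, and not the Felkin model, may decide the face of the aldehyde, giving the 9R alcohol or a mixture. The fallback sets out from 26 and comes back at 27, and sets C9 by hydride delivery instead of C–C bond formation. The same ring closure is run without regard to selectivity, giving the (9R)-epimer of 27 F6 together with 27. The mixture is oxidised with Dess–Martin periodinane to (6R,7S,8R)-14,15-bis[(tert-butyldiphenylsilyl)oxy]-8-[(2S)-2-methylbutanoyloxy]-9-oxogermacra-1(10)Z,4E,11(13)-trien-12,6-olide F7. 1,2-Reduction of this enone with NaBH4/CeCl3·7H2O in MeOH at −78 °C from the outer face of the ring gives 27.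

Further compounds
F1 | step 11 | (4R)-4-(2,2-dibromoethenyl)-2,2-dimethyl-1,3-dioxolane | BrC(Br)=C[C@@H]1COC(C)(C)O1
F2 | step 11 | methyl 3-[(4R)-2,2-dimethyl-1,3-dioxolan-4-yl]prop-2-ynoate | COC(=O)C#C[C@@H]1COC(C)(C)O1
F3 | step 11 | methyl (2Z)-3-[(4R)-2,2-dimethyl-1,3-dioxolan-4-yl]-2-[(4,4,5,5-tetramethyl-1,3,2-dioxaborolan-2-yl)methyl]prop-2-enoate | COC(=O)/C(CB1OC(C)(C)C(C)(C)O1)=C\[C@@H]1COC(C)(C)O1
F4 | step 11 | O6-pinacolboryl derivative of 20 | C=C(C(=O)OC)[C@@H]([C@H](OB1OC(C)(C)C(C)(C)O1)/C=C(/CO[Si](c1ccccc1)(c1ccccc1)C(C)(C)C)CC/C=C(\I)CO[Si](c1ccccc1)(c1ccccc1)C(C)(C)C)[C@@H]1COC(C)(C)O1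
F5 | step 15 | (1R)-2-hydroxy-1-[(2R,3S)-2-(iododienyl)-4-methylidene-5-oxooxolan-3-yl]ethyl (2S)-2-methylbutanoate | C=C1C(=O)O[C@H](/C=C(/CO[Si](c2ccccc2)(c2ccccc2)C(C)(C)C)CC/C=C(\I)CO[Si](c2ccccc2)(c2ccccc2)C(C)(C)C)[C@H]1[C@@H](OC(=O)[C@@H](C)CC)CO
F6 | step 16 | (6R,7S,8R,9R)-14,15-bis[(tert-butyldiphenylsilyl)oxy]-9-hydroxy-8-[(2S)-2-methylbutanoyloxy]germacra-1(10)Z,4E,11(13)-trien-12,6-olide | C=C1C(=O)O[C@@H]2/C=C(/CO[Si](c3ccccc3)(c3ccccc3)C(C)(C)C)CC/C=C(/CO[Si](c3ccccc3)(c3ccccc3)C(C)(C)C)[C@@H](O)[C@H](OC(=O)[C@@H](C)CC)[C@@H]12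
F7 | step 16 | (6R,7S,8R)-14,15-bis[(tert-butyldiphenylsilyl)oxy]-8-[(2S)-2-methylbutanoyloxy]-9-oxogermacra-1(10)Z,4E,11(13)-trien-12,6-olide | C=C1C(=O)O[C@@H]2/C=C(/CO[Si](c3ccccc3)(c3ccccc3)C(C)(C)C)CC/C=C(/CO[Si](c3ccccc3)(c3ccccc3)C(C)(C)C)C(=O)[C@H](OC(=O)[C@@H](C)CC)[C@@H]12
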